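**Plan**

Retrosynthetic cuts, in order: C5–OOH (back to a C4=C5 alkene with C15 as a methyl group); the C8 acetate and C12 methyl ester (back to a cis 12,8β-lactone); C11=C13; the C3 ester; the carbinol C–H bonds at C3 and C8 (back to ketones); then the skeletal bonds C9–C10, C8–C9 and C6–C7.
Enabling feature: ring A (C1–C5, C10) bears oxygen at C3, the one-carbon branch C15 at C4 and methyl C14 on C10, para to C3, which is the pattern of a 2,4-dimethylphenol. C9 of ring B is bonded to that para carbon, next to C5 that carries C6, so a phenoxide can be alkylated at C10 by a C9 electrophile hanging from C5.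
Forward order: the arene that becomes ring A is made first, and C6–C7 joins it to a succinate unit (C7, C8, C11, C12). Diazomethane adds C9, ring B closes through C9–C10 with dearomatisation, and a temporary lactone ring forms at C8–O and is opened again once C13 is in place.
Stereochemistry: C7 comes from an Evans alkylation with (R)-4-benzyl-2-oxazolidinone, and C10 is relayed from C7 in the ring closure. The β-axial C14 methyl then sends hydride to the α face of C8 and C3 and singlet oxygen to the α face of C5.

Key step: step 9

Remark: the SMILES is read as 3S,5S,7R,8R,10R, that is 3β-isobutyryloxy, 5α-hydroperoxy, 7α-H, 8β-acetoxy and 10β-methyl. Eudesmane numbering is used throughout, and bicyclic compounds that still lack C13 are named as 13-noreudesmanes.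
Remark: diazomethane is assumed to be an ethereal solution freshly made from commercial N-methyl-N-nitroso-p-toluenesulfonamide.

**Route**

Step 1
Reactants: 1 3-methoxy-2-methylbenzoic acid
Product: 2 3-methoxy-2,6-dimethylbenzoic acid
Conditions: Pd(OAc)2 (10 mol %), MeB(OH)2, Ag2CO3, 1,4-benzoquinone, K2HPO4, t-BuOH, 100 °C
Reagents that add atoms: methylboronic acid, CB(O)O
Why: Carboxylate-directed ortho C–H methylation by divalent palladium with a methylboron reagent is established for 2-substituted benzoic acids, and since C6 is the only free ortho position one product is expected, whereas strong-base metalation would deprotonate the C2 methyl group instead.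

Step 2
Reactants: 2 3-methoxy-2,6-dimethylbenzoic acid
Product: 3 (3-methoxy-2,6-dimethylphenyl)methanol
Conditions: BH3·THF, THF, 0 °C to reflux; then H2O
Reagents that add atoms: none
Why: Borane reduction of a carboxylic acid runs through acyloxyboranes, works even with both ortho positions substituted and leaves the aryl methyl ether untouched.

Step 3
Reactants: 3 (3-methoxy-2,6-dimethylphenyl)methanol
Product: 4 3-(bromomethyl)-2,4-dimethylphenol
Conditions: BBr3, CH2Cl2, −78 to 0 °C; then H2O
Reagents that add atoms: boron tribromide, BrB(Br)Br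
Why: Boron tribromide cleaves the aryl methyl ether and at the same time turns the benzylic alcohol into the bromide, a double role known for methoxybenzyl alcohols, and the meta relation of OH and CH2Br rules out quinone methide formation.

Step 4
Reactants: 4 3-(bromomethyl)-2,4-dimethylphenol
Product: 5 [3-(bromomethyl)-2,4-dimethylphenoxy]triisopropylsilane
Conditions: i-Pr3SiOTf, 2,6-lutidine, CH2Cl2, 0 °C
Reagents that add atoms: triisopropylsilyl trifluoromethanesulfonate, CC(C)[Si](OS(=O)(=O)C(F)(F)F)(C(C)C)C(C)C
Why: Phenol silylation with a silyl triflate and a non-nucleophilic pyridine base is fast and brings in no nucleophile that could attack the benzylic bromide, and the bulky aryl silyl ether is chosen because it should survive the enolate, hydroperoxide and HBr steps yet fall to fluoride.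

Step 5
Reactants: 6 4-tert-butoxy-4-oxobutanoic acid; 7 (R)-4-benzyl-1,3-oxazolidin-2-one
Product: 9 tert-butyl 4-[(4R)-4-benzyl-2-oxo-1,3-oxazolidin-3-yl]-4-oxobutanoate, via mixed pivalic anhydride 8 (not isolated)
Conditions: t-BuCOCl, Et3N, THF, −20 °C; then LiCl, 7, −20 °C to rt
Reagents that add atoms: none
Why: N-acylation of an oxazolidinone through a mixed pivalic anhydride under LiCl/Et3N activation is the standard mild route to Evans imides, the nitrogen attacking the less hindered succinyl carbonyl.

Step 6
Reactants: 9 tert-butyl 4-[(4R)-4-benzyl-2-oxo-1,3-oxazolidin-3-yl]-4-oxobutanoate; 5 [3-(bromomethyl)-2,4-dimethylphenoxy]triisopropylsilane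
Product: 11 tert-butyl (3R)-4-[(4R)-4-benzyl-2-oxo-1,3-oxazolidin-3-yl]-3-[2,6-dimethyl-3-(triisopropylsilyloxy)benzyl]-4-oxobutanoate, via sodium enolate 10 (not isolated)
Conditions: NaN(SiMe3)2, THF, −78 °C; then 5, −78 to −20 °C
Reagents that add atoms: none
Why: In this Evans asymmetric alkylation the imide α-CH2 is more acidic than the ester α-CH2, so the chelated (Z)-enolate 10 forms regioselectively, the auxiliary benzyl group blocks one face, and the benzylic bromide adds to the open face to form C6–C7 and set C7 as R.

Step 7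
Reactants: 11 tert-butyl (3R)-4-[(4R)-4-benzyl-2-oxo-1,3-oxazolidin-3-yl]-3-[2,6-dimethyl-3-(triisopropylsilyloxy)benzyl]-4-oxobutanoate
Product: 13 (2R)-4-tert-butoxy-2-[2,6-dimethyl-3-(triisopropylsilyloxy)benzyl]-4-oxobutanoic acid, via peroxy acid 12 (not isolated)
Conditions: LiOH, H2O2, THF–H2O, 0 °C; then aq. Na2SO3; then 1 M HCl to pH 3
Reagents that add atoms: hydrogen peroxide, OO
Why: Hydroperoxide cleavage of an Evans imide attacks the exocyclic carbonyl even in α-branched cases, sulfite reduces the peroxy acid, and the tert-butyl ester, the hindered aryl silyl ether and C7 should be unaffected at 0 °C.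

Step 8
Reactants: 13 (2R)-4-tert-butoxy-2-[2,6-dimethyl-3-(triisopropylsilyloxy)benzyl]-4-oxobutanoic acid
Product: 16 tert-butyl (3R)-5-bromo-3-[2,6-dimethyl-3-(triisopropylsilyloxy)benzyl]-4-oxopentanoate, via mixed carbonic anhydride 14 (not isolated), via diazoketone 15 (not isolated)
Conditions: i-BuOCOCl, N-methylmorpholine, THF, −20 °C; CH2N2, Et2O, 0 °C; then 48 % aq. HBr, 0 °C
Reagents that add atoms: diazomethane, C=[N+]=[N-]; hydrogen bromide, Br
Why: Acylation of diazomethane by a mixed carbonic anhydride (the first stage of the Arndt–Eistert sequence) followed by hydrobromination of the diazoketone is routine for α-chiral acids that carry tert-butyl-based groups, and it adds C9 without touching C7.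

Step 9
Reactants: 16 tert-butyl (3R)-5-bromo-3-[2,6-dimethyl-3-(triisopropylsilyloxy)benzyl]-4-oxopentanoate
Product: 18 tert-butyl 3,8-dioxo-13-noreudesma-1,4-dien-12-oate (7α-H and 10β-methyl), via tetrabutylammonium phenoxide 17 (not isolated)
Conditions: n-Bu4NF (1.0 equiv, slow addition), THF (0.002 M), −20 °C to rt
Reagents that add atoms: none
Why: Fluoride removes the silyl group and leaves the loosely ion-paired phenoxide 17, whose para carbon C10 displaces bromide from the carbonyl-activated C9 in an intramolecular SN2 reaction, so that C9–C10 forms, C10 becomes quaternary with C14 in place and ring A emerges as the cross-conjugated dienone with its ketone at C3. The closest known reaction type is the Ar2-6 alkylative dearomatisation of phenoxides (Winstein–Masamune type), including its fluoride-triggered form from aryl silyl ethers. Ring B closes in the 6-exo-tet mode. C10 is controlled by C7: in the chair-like transition state the CH2CO2t-Bu arm lies equatorial, C9 reaches the α face of the arene and C14 is pushed to the β face, and any C10 epimer is a diastereomer that chromatography should remove. The step needs C10 over C4 and carbon over oxygen: C4 is wedged between the oxide and the side chain and would give the less stable linearly conjugated dienone, a non-coordinating cation withholds the metal assistance that favours ortho attack, the oxygen cannot reach C9 within the same molecule, and high dilution with slow fluoride addition holds back ether formation between two molecules. Because no base beyond one equivalent of phenoxide is present, enolisation toward C7 and Favorskii contraction should stay slow, and after closure the equatorial C7 arm is also the thermodynamically preferred one.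

Step 10
Reactants: 18 tert-butyl 3,8-dioxo-13-noreudesma-1,4-dien-12-oate
Product: 19 tert-butyl 3,8-dioxo-13-noreudesm-4-en-12-oate
Conditions: H2 (1 atm), RhCl(PPh3)3 (10 mol %), toluene–EtOH, rt
Reagents that add atoms: none
Why: Homogeneous hydrogenation with RhCl(PPh3)3 saturates only the disubstituted C1=C2 bond of cross-conjugated 1,4-dien-3-ones, as known for santonin-type and steroidal dienones, because the tetrasubstituted C4=C5 bond cannot bind to rhodium.

Step 11
Reactants: 19 tert-butyl 3,8-dioxo-13-noreudesm-4-en-12-oate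
Product: 20 tert-butyl 8β-hydroxy-3-oxo-13-noreudesm-4-en-12-oate
Conditions: LiBH(s-Bu)3 (1.05 equiv), THF, −78 °C; then AcOH
Reagents that add atoms: none
Why: In this hindered trialkylborohydride reduction the saturated C8 ketone should react faster than the conjugated, α-methylated C3 enone, and hydride enters from the equatorial α side away from the axial C14 methyl, giving the axial 8β-alcohol cis to the C7 arm.

Step 12
Reactants: 20 tert-butyl 8β-hydroxy-3-oxo-13-noreudesm-4-en-12-oate
Product: 22 3-oxo-13-noreudesm-4-en-12,8β-olide (cis-fused), via hydroxy acid 21 (not isolated)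
Conditions: CF3CO2H, CH2Cl2, 0 °C to rt
Reagents that add atoms: none
Why: Acidolysis of the tert-butyl ester gives hydroxy acid 21, whose axial 8β-OH and equatorial C7 acetic acid arm are cis and should close spontaneously to the γ-lactone, while the enone is inert to the acid and C7 is no longer epimerisable.

Step 13
Reactants: 22 3-oxo-13-noreudesm-4-en-12,8β-olide
Product: 23 3β-hydroxy-13-noreudesm-4-en-12,8β-olide
Conditions: NaBH4, CeCl3·7H2O, MeOH, −20 °C
Reagents that add atoms: none
Why: Luche reduction gives clean 1,2-reduction of the enone without touching the lactone, and axial hydride delivery from the α face, as in steroidal and eudesmane 4-en-3-ones, gives the pseudo-equatorial 3β-alcohol.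

Step 14
Reactants: 23 3β-hydroxy-13-noreudesm-4-en-12,8β-olide
Product: 27 3β-hydroxyeudesma-4,11(13)-dien-12,8β-olide, via dilithium alkoxide enolate 24 (not isolated), via Mannich base 25 (not isolated), via methiodide 26 (not isolated)
Conditions: LiN(i-Pr)2 (2.3 equiv), THF, −78 °C; CH2=NMe2+ I−, −78 °C to rt; H2O; then MeI, THF, rt; then aq. NaHCO3, CH2Cl2
Reagents that add atoms: N,N-dimethylmethyleneiminium iodide (Eschenmoser's salt), C=[N+](C)C.[I-]
Why: In this lactone α-methylenation by the Mannich route, two equivalents of amide base give 24, the iminium salt aminomethylates C11, and quaternisation followed by mild Hofmann-type elimination gives C11=C13, a sequence that tolerates free hydroxy groups and is run here before any enolisable ester is present.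

Step 15
Reactants: 27 3β-hydroxyeudesma-4,11(13)-dien-12,8β-olide
Product: 28 3β-isobutyryloxyeudesma-4,11(13)-dien-12,8β-olide
Conditions: (i-PrCO)2O, DMAP, Et3N, CH2Cl2, 0 °C to rt
Reagents that add atoms: isobutyric anhydride, CC(C)C(=O)OC(=O)C(C)C
Why: DMAP-catalysed acyl transfer to the only hydroxy group proceeds with retention at C3 and is routine for hydroxy α-methylene lactones.

Step 16
Reactants: 28 3β-isobutyryloxyeudesma-4,11(13)-dien-12,8β-olide
Product: 30 methyl 8β-hydroxy-3β-isobutyryloxyeudesma-4,11(13)-dien-12-oate, via potassium carboxylate 29 (not isolated)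
Conditions: KOH (1.05 equiv), THF–H2O, 0 °C; evaporation; then MeI, DMF, rt
Reagents that add atoms: potassium hydroxide, [K+].[OH-]; iodomethane, CI
Why: The γ-lactone should saponify much faster than the α-branched isobutyrate of a hindered secondary alcohol, so one equivalent of hydroxide opens only the lactone by acyl–oxygen cleavage with retention at C8, and SN2 methylation of carboxylate 29 without acidification avoids the hydroxy acid that would relactonise.

Step 17
Reactants: 30 methyl 8β-hydroxy-3β-isobutyryloxyeudesma-4,11(13)-dien-12-oate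
Product: 31 methyl 8β-acetoxy-3β-isobutyryloxyeudesma-4,11(13)-dien-12-oate
Conditions: Ac2O (excess), DMAP, Et3N, CH2Cl2, rt, on crude 30
Reagents that add atoms: acetic anhydride, CC(=O)OC(C)=O
Why: DMAP-catalysed acetylation with a large excess of anhydride caps the hindered axial 8β-alcohol with retention and should outrun relactonisation of the unpurified hydroxy ester.

Step 18
Reactants: 31 methyl 8β-acetoxy-3β-isobutyryloxyeudesma-4,11(13)-dien-12-oate
Product: 32 methyl 8β-acetoxy-5α-hydroperoxy-3β-isobutyryloxyeudesma-4(15),11(13)-dien-12-oate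
Conditions: O2, tetraphenylporphyrin (cat.), visible light, CH2Cl2, −20 °C
Reagents that add atoms: dioxygen, O=O
Why: In this Schenck ene reaction singlet oxygen attacks the only electron-rich alkene (the acrylate is inert) from the α face opposite the axial C14 methyl, bonds to C5 and takes a hydrogen from the freely rotating C15 methyl, because on that face H-6α is pseudo-equatorial and misaligned and H-3α is deactivated by the geminal acyloxy group, which gives the 5α-hydroperoxide and the C4=C15 methylene.

**Compound list**

1 | 3-methoxy-2-methylbenzoic acid | COc1cccc(C(=O)O)c1C | starting material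
2 | 3-methoxy-2,6-dimethylbenzoic acid | COc1ccc(C)c(C(=O)O)c1C | intermediate
3 | (3-methoxy-2,6-dimethylphenyl)methanol | COc1ccc(C)c(CO)c1C | intermediate
4 | 3-(bromomethyl)-2,4-dimethylphenol | Cc1ccc(O)c(C)c1CBr | intermediate
5 | [3-(bromomethyl)-2,4-dimethylphenoxy]triisopropylsilane | Cc1ccc(O[Si](C(C)C)(C(C)C)C(C)C)c(C)c1CBr | intermediate
6 | 4-tert-butoxy-4-oxobutanoic acid (mono-tert-butyl succinate) | CC(C)(C)OC(=O)CCC(=O)O | starting material
7 | (R)-4-benzyl-1,3-oxazolidin-2-one | O=C1N[C@H](Cc2ccccc2)CO1 | starting material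
8 | 4-tert-butoxy-4-oxobutanoic pivalic anhydride | CC(C)(C)OC(=O)CCC(=O)OC(=O)C(C)(C)C | intermediate
9 | tert-butyl 4-[(4R)-4-benzyl-2-oxo-1,3-oxazolidin-3-yl]-4-oxobutanoate | CC(C)(C)OC(=O)CCC(=O)N1C(=O)OC[C@H]1Cc1ccccc1 | intermediate
10 | sodium (Z)-enolate of 9 | CC(C)(C)OC(=O)C/C=C(\[O-])N1C(=O)OC[C@H]1Cc1ccccc1.[Na+] | intermediate
11 | tert-butyl (3R)-4-[(4R)-4-benzyl-2-oxo-1,3-oxazolidin-3-yl]-3-[2,6-dimethyl-3-(triisopropylsilyloxy)benzyl]-4-oxobutanoate | CC(C)(C)OC(=O)C[C@@H](Cc1c(C)ccc(O[Si](C(C)C)(C(C)C)C(C)C)c1C)C(=O)N1C(=O)OC[C@H]1Cc1ccccc1 | intermediate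
12 | (2R)-4-tert-butoxy-2-[2,6-dimethyl-3-(triisopropylsilyloxy)benzyl]-4-oxobutaneperoxoic acid | CC(C)(C)OC(=O)C[C@@H](Cc1c(C)ccc(O[Si](C(C)C)(C(C)C)C(C)C)c1C)C(=O)OO | intermediate
13 | (2R)-4-tert-butoxy-2-[2,6-dimethyl-3-(triisopropylsilyloxy)benzyl]-4-oxobutanoic acid | CC(C)(C)OC(=O)C[C@@H](Cc1c(C)ccc(O[Si](C(C)C)(C(C)C)C(C)C)c1C)C(=O)O | intermediate
14 | isobutyl carbonic anhydride of 13 | CC(C)(C)OC(=O)C[C@@H](Cc1c(C)ccc(O[Si](C(C)C)(C(C)C)C(C)C)c1C)C(=O)OC(=O)OCC(C)C | intermediate
15 | tert-butyl (3R)-5-diazo-3-[2,6-dimethyl-3-(triisopropylsilyloxy)benzyl]-4-oxopentanoate | CC(C)(C)OC(=O)C[C@@H](Cc1c(C)ccc(O[Si](C(C)C)(C(C)C)C(C)C)c1C)C(=O)C=[N+]=[N-] | intermediate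
16 | tert-butyl (3R)-5-bromo-3-[2,6-dimethyl-3-(triisopropylsilyloxy)benzyl]-4-oxopentanoate | CC(C)(C)OC(=O)C[C@@H](Cc1c(C)ccc(O[Si](C(C)C)(C(C)C)C(C)C)c1C)C(=O)CBr | intermediate
17 | tetrabutylammonium 3-[(2R)-4-bromo-2-(2-tert-butoxy-2-oxoethyl)-3-oxobutyl]-2,4-dimethylphenoxide | CC(C)(C)OC(=O)C[C@@H](Cc1c(C)ccc([O-])c1C)C(=O)CBr.CCCC[N+](CCCC)(CCCC)CCCC | intermediate
18 | tert-butyl 3,8-dioxo-13-noreudesma-1,4-dien-12-oate (7α-H, 10β-methyl) | CC(C)(C)OC(=O)C[C@H]1CC2=C(C)C(=O)C=C[C@]2(C)CC1=O | intermediate
19 | tert-butyl 3,8-dioxo-13-noreudesm-4-en-12-oate | CC(C)(C)OC(=O)C[C@H]1CC2=C(C)C(=O)CC[C@]2(C)CC1=O | intermediate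
20 | tert-butyl 8β-hydroxy-3-oxo-13-noreudesm-4-en-12-oate | CC(C)(C)OC(=O)C[C@H]1CC2=C(C)C(=O)CC[C@]2(C)C[C@H]1O | intermediate
21 | 8β-hydroxy-3-oxo-13-noreudesm-4-en-12-oic acid | OC(=O)C[C@H]1CC2=C(C)C(=O)CC[C@]2(C)C[C@H]1O | intermediate
22 | 3-oxo-13-noreudesm-4-en-12,8β-olide (cis-fused, 7α-H, 8α-H) | O=C1C[C@H]2CC3=C(C)C(=O)CC[C@]3(C)C[C@H]2O1 | intermediate
23 | 3β-hydroxy-13-noreudesm-4-en-12,8β-olide | O=C1C[C@H]2CC3=C(C)[C@@H](O)CC[C@]3(C)C[C@H]2O1 | intermediate
24 | dilithium alkoxide enolate of 23 | [Li+].[Li+].[O-]C1=C[C@H]2CC3=C(C)[C@@H]([O-])CC[C@]3(C)C[C@H]2O1 | intermediate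
25 | 13-(dimethylamino)-3β-hydroxyeudesm-4-en-12,8β-olide (C11 epimers) | O=C1C(CN(C)C)[C@H]2CC3=C(C)[C@@H](O)CC[C@]3(C)C[C@H]2O1 | intermediate
26 | N-methyl ammonium iodide of 25 (C11 epimers) | O=C1C(C[N+](C)(C)C)[C@H]2CC3=C(C)[C@@H](O)CC[C@]3(C)C[C@H]2O1.[I-] | intermediate
27 | 3β-hydroxyeudesma-4,11(13)-dien-12,8β-olide | O=C1C(=C)[C@H]2CC3=C(C)[C@@H](O)CC[C@]3(C)C[C@H]2O1 | intermediate
28 | 3β-isobutyryloxyeudesma-4,11(13)-dien-12,8β-olide | O=C1C(=C)[C@H]2CC3=C(C)[C@@H](OC(=O)C(C)C)CC[C@]3(C)C[C@H]2O1 | intermediate
29 | potassium 8β-hydroxy-3β-isobutyryloxyeudesma-4,11(13)-dien-12-oate | [K+].[O-]C(=O)C(=C)[C@H]1CC2=C(C)[C@@H](OC(=O)C(C)C)CC[C@]2(C)C[C@H]1O | intermediate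
30 | methyl 8β-hydroxy-3β-isobutyryloxyeudesma-4,11(13)-dien-12-oate | COC(=O)C(=C)[C@H]1CC2=C(C)[C@@H](OC(=O)C(C)C)CC[C@]2(C)C[C@H]1O | intermediate
31 | methyl 8β-acetoxy-3β-isobutyryloxyeudesma-4,11(13)-dien-12-oate | COC(=O)C(=C)[C@H]1CC2=C(C)[C@@H](OC(=O)C(C)C)CC[C@]2(C)C[C@H]1OC(C)=O | intermediate
32 | methyl (3S,5S,7R,8R,10R)-8β-acetoxy-5α-hydroperoxy-3β-isobutyryloxyeudesma-4(15),11(13)-dien-12-oate | C=C(C(=O)OC)[C@H]1C[C@@]2(OO)C(=C)[C@@H](OC(=O)C(C)C)CC[C@]2(C)C[C@H]1OC(C)=O | target

**Step count and risks**

Total step count: 18. Longest linear sequence: 17 (steps 1–4 and 6–18; step 5 runs in parallel).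

Steps most likely to fail:

Step 9. Several processes may compete with the desired closure:
- ether formation between the phenoxide of one molecule and the bromoketone of another;
- attack through C4 instead of C10;
- weak discrimination between the two arene faces;
- enolisation of the bromoketone, leading to C7 epimerisation or Favorskii contraction.

The fallback keeps the C9–C10 disconnection but replaces the anionic alkylation by an acid-promoted aryl participation. It sets out from diazoketone 15, isolated by stopping step 8 before the HBr quench, and comes back to the route at 18. n-Bu4NF in THF at 0 °C would free the phenol, to which the base-stable diazoketone is indifferent, giving tert-butyl (3R)-5-diazo-3-(3-hydroxy-2,6-dimethylbenzyl)-4-oxopentanoate F1. Brief exposure of F1 to CF3CO2H in CH2Cl2 at −20 °C would protonate the diazo carbon. The phenol ring would then capture C9 at C10 with loss of nitrogen to give 18. No phenoxide, free base or alkyl halide is present, so ether formation and enolisation are taken out, and the short contact time at low temperature should spare the tert-butyl ester.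

Step 16. Three processes may interfere: saponification of the isobutyrate alongside the lactone, conjugate addition of hydroxide at C13, and relactonisation while the hydroxy ester is handled. The fallback postpones the isobutyrate until the lactone is open. It sets out from 27 and comes back at 30. KOH in THF–H2O would open the lactone of 27, which holds no other ester, to potassium 3β,8β-dihydroxyeudesma-4,11(13)-dien-12-oate F2. MeI in DMF would convert it into methyl 3β,8β-dihydroxyeudesma-4,11(13)-dien-12-oate F3. One equivalent of isobutyric anhydride with DMAP at −20 °C should then acylate the open, pseudo-equatorial allylic 3β-OH in preference to the axial 8β-OH, which is syn-axial to C14, giving 30.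

Step 11. Competing 1,2-reduction of the C3 enone by the borohydride may erode chemoselectivity. The fallback gives up on selective mono-reduction. It sets out from 19 and comes back at 20. Excess LiBH(s-Bu)3 would reduce both carbonyl groups, C8 still from the α side, to tert-butyl 3ξ,8β-dihydroxy-13-noreudesm-4-en-12-oate F4. MnO2 in CH2Cl2 would then re-oxidise only the allylic C3 alcohol to the enone of 20.

**Further compounds**

F1 | step 9 | tert-butyl (3R)-5-diazo-3-(3-hydroxy-2,6-dimethylbenzyl)-4-oxopentanoate | CC(C)(C)OC(=O)C[C@@H](Cc1c(C)ccc(O)c1C)C(=O)C=[N+]=[N-]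
F2 | step 16 | potassium 3β,8β-dihydroxyeudesma-4,11(13)-dien-12-oate | [K+].[O-]C(=O)C(=C)[C@H]1CC2=C(C)[C@@H](O)CC[C@]2(C)C[C@H]1O
F3 | step 16 | methyl 3β,8β-dihydroxyeudesma-4,11(13)-dien-12-oate | COC(=O)C(=C)[C@H]1CC2=C(C)[C@@H](O)CC[C@]2(C)C[C@H]1O
F4 | step 11 | tert-butyl 3ξ,8β-dihydroxy-13-noreudesm-4-en-12-oate (C3 epimers) | CC(C)(C)OC(=O)C[C@H]1CC2=C(C)C(O)CC[C@]2(C)C[C@H]1O
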